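The second nucleophile takes the intermediate faster than the first does at their charged concentrations, so with both in the flask at charge target falls behind the other capture product, and the question is how far each recipe shifts that comparison.

| flask | substrate | first nucleophile | second nucleophile | temperature | time | remark |
|---|---|---|---|---|---|---|
| alder | 23 mM (in portions, 3, over 8.0 s) | 16.1 mM | 46.0 mM | 60 °C | 10 s | first portion at the start, last at 8.0 s |
| birch | 23 mM (fed, over 2.0 s) | 16.1 mM | 46.0 mM | 60 °C | 10 s | all else is in the flask from the start; the feed brings no volume worth counting |
| larch | 23 mM | 16.1 mM | 46.0 mM (fed, over 8.0 s) |  | 10 s | the addition at 40 °C, then warmed to 60 °C; the feed brings no volume worth counting |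
| maple | 23 mM | 16.1 mM | 46.0 mM | 60 °C | 10 s | everything together at the start |
| ash | 23 mM (fed, over 8.0 s) | 16.1 mM | 46.0 mM | 60 °C | 10 s | all else is in the flask from the start; the feed brings no volume worth counting |

* the flask with the highest share of target in target plus other capture product ("all alike" if they lie within 1.5 percentage points) (alder / birch / larch / maple / ash / all alike)
* share of target in target plus other capture product at the end, alder
* share of target in target plus other capture product at the end, birch
* share of target in target plus other capture product at the end, larch
* share of target in target plus other capture product at the end, maple
* share of target in target plus other capture product at the end, ash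

- amounts and yields of target count crystals too
- given per volume of solution although it is solid: crystals
- the constants hold at 60 °C; other temperatures follow from the activation energies and enthalpies

    target ⇌ isomer of the product (K1 = 0.34, k1 = 0.031 s⁻¹, Ea1 = 86.0 kJ mol⁻¹, ΔH1 = −64.0 kJ mol⁻¹)
    first nucleophile + intermediate → target (k2 = 220 M⁻¹ s⁻¹, Ea2 = 48.0 kJ mol⁻¹)
    substrate → intermediate (k3 = 0.12 s⁻¹, Ea3 = 74.0 kJ mol⁻¹)
    crystals ⇌ target, rate k4*(cs4 - [target]) while solid is left; crystals form when [target] > cs4 (cs4 = 20 mM, k4 = 0.71 s⁻¹)
    second nucleophile + intermediate → other capture product (k5 = 140 M⁻¹ s⁻¹, Ea5 = 56.0 kJ mol⁻¹)
    first nucleophile + target → over-reaction product (k6 = 7.7 M⁻¹ s⁻¹, Ea6 = 57.0 kJ mol⁻¹)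
    intermediate → solvolysis product (k7 = 0.22 s⁻¹, Ea7 = 83.0 kJ mol⁻¹)
    (constants at 60 °C)

I build maple first, because its recipe puts the charges together at the start. With the main path alone, substrate opens to the intermediate with a constant κ = 0.12 s⁻¹. In maple the intermediate lasts far less time than the substrate that feeds it, with a half-life of 0.11 s by capture with the second nucleophile alone against 5.8 s for the substrate opening alone, so I let it divide at once. The two captures are pseudo-first-order, with rates a = 3.54 s⁻¹ for the first nucleophile and b = 6.44 s⁻¹ for the second. The split S = a/(a + b) is then 35.5%, and in this first picture, with both nucleophiles held at their charges, S is the share asked for.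

Next I add solvolysis. It takes 2.16% of the intermediate, and as a loss running beside the two captures it leaves the ratio of their products as it was. Crystals come next, and they do not enter: target cannot exceed the charge of first nucleophile, 16.1 mM, which is less than the solubility of 20 mM.

Last I add the steps that consume target, over-reaction and isomerisation, with the first nucleophile held at its charge and the return from the isomer ignored. Together they drain target at λ = 0.155 s⁻¹. Target is fed in proportion to e^(−κt) and drained at λ, and integrating that single rate gives the kept fraction, w = κ/(λ − κ) · (e^(−κt) − e^(−λt)) / (1 − e^(−κt)), the part of the target made up to time t that is still there. At 10 s this gives w = 0.436, and the share S·w/(S·w + 1 − S) falls to 19.4% for maple.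

Feeding substrate, as alder, birch and ash do, leaves a and b unchanged and makes the target younger at the reading, so I expect those flasks a little above maple. Larch is different. With the second nucleophile rising steadily over 8.0 s, its capture rate grows from nothing to b, and averaging the split over that time gives (a/b)·ln(1 + b/a) = 57.0%, more than S. That figure uses the constants at the reference temperature, and the cold should push it further, since the first capture has the lower activation energy, 48.0 kJ mol⁻¹ against 56.0 kJ mol⁻¹. I stake on larch as highest but give it no number, because I have not reckoned how its turnover divides between the feed and the warm end.

The forecast also names larch, with 22.5% for alder, 21.5% for birch, 38% for larch, 21% for maple and 23% for ash, on the ground that the slow feed “lets the first nucleophile take most of the early intermediate”.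

The simulation gives 24.0% for alder, 22.1% for birch, 37.0% for larch, 21.2% for maple and 24.8% for ash, so larch stands highest. At the end of maple, the first nucleophile stands at 56.8% of its own charge, whereas my λ held it at the full charge. Turned round, the maple result with the same S asks for a kept fraction of 0.489, against my 0.436.

Now take the maple flask read at 6.0 s. S stays the same, and the kept fraction rises to 0.616, which gives a share of 25.3%. The computed share at that reading is 25.7%.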